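**Retrosynthetic overview**

- The strategy rests on ring A (C1–C5 plus C9), an aroylphloroglucinol in dearomatised form, bridged by C6–C7–C8, with C7 carried as an exocyclic methylene that later becomes the endo prenyl group.
- Target ⇐ deprotection ⇐ exo-face hydroboration of the C7 methylene and B-alkyl Suzuki coupling with 1-bromo-2-methylpropene.
- Ring B ⇐ C5–C6 bond by intramolecular Tsuji–Trost C-allylation of a dearomatised aroylphloroglucinol whose quaternary C1 carries C8 and a 2-(carbonatomethyl)allyl arm.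
- C1–C8 (two adjacent quaternary carbons) ⇐ dearomative Claisen rearrangement of an aryl allyl ether with a geometrically defined tetrasubstituted alkene; the racemate is resolved before the key step.
- Ring order: ring A is the phloroglucinol ring (built first, dearomatised in the Claisen step); ring B closes in the key step.

Key step: step 10

Remark: enolised β-triketones are drawn as one tautomer and CIP labels refer to that tautomer; O-methylation in step 11 is assumed to occur at the less hindered C4 oxygen (the C2–O regioisomer would converge on the same target in step 14).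

**Route**

Step 1
Reactants: 1 phloroglucinol; 2 3-hydroxybenzoic acid
Product: 3 (3-hydroxyphenyl)(2,4,6-trihydroxyphenyl)methanone
Conditions: BF3·OEt2, 90 °C; then H2O
Reagents that add atoms: none
Why: Friedel–Crafts acylation of the threefold-symmetric, very electron-rich arene by the BF3-activated acid should stop at the monoketone, whose chelated carbonyl deactivates the ring.

Step 2
Reactants: 3 (3-hydroxyphenyl)(2,4,6-trihydroxyphenyl)methanone; 4 prenyl bromide
Product: 5 (3-hydroxyphenyl)[2,4,6-trihydroxy-3,5-bis(3-methylbut-2-en-1-yl)phenyl]methanone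
Conditions: 4 (2.1 equiv), 5% aq KOH, 0 °C
Reagents that add atoms: none
Why: C-alkylation of the phloroglucinol polyanion in water, where hydrogen bonding disfavours O-alkylation, should place one prenyl group on each of the two free ring carbons.

Step 3
Reactants: 5 (3-hydroxyphenyl)[2,4,6-trihydroxy-3,5-bis(3-methylbut-2-en-1-yl)phenyl]methanone
Product: 6 [2,4,6-trihydroxy-3,5-bis(3-methylbut-2-en-1-yl)phenyl]{3-[tri(propan-2-yl)silyloxy]phenyl}methanone
Conditions: TIPSCl (1.1 equiv), imidazole, DMF, 0 °C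
Reagents that add atoms: chlorotri(propan-2-yl)silane (TIPSCl), CC(C)[Si](Cl)(C(C)C)C(C)C
Why: Silylation with the bulky chloride should select the only unhindered phenol, since the three phloroglucinol hydroxyls are each flanked by two substituents (two are chelated to the ketone) and any silyl ether formed at the acidic 4-OH is labile on aqueous work-up.

Step 4
Reactants: 7 5-bromo-2-methylpent-2-ene; 8 but-2-yn-1-ol
Product: 11 (2Z)-2-(hydroxymethyl)-3,7-dimethylocta-2,6-dienal, via homoprenylmagnesium bromide 9 (not isolated), via vinylmagnesium alkoxide 10 (not isolated)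
Conditions: 7 (3 equiv), Mg, THF; then 8, Fe(acac)3 (0.15 equiv), THF, −78 → 0 °C; then DMF, −40 °C → rt; aq NH4Cl
Reagents that add atoms: N,N-dimethylformamide, CN(C)C=O
Why: Alkoxide-directed, iron-catalysed syn-carbomagnesiation of the propargylic alcohol puts the homoprenyl group on the distal alkyne carbon and magnesium on the proximal one on the same side, so formylation of the vinyl Grignard with retention places CHO cis to the homoprenyl chain and leaves CH2OH cis to methyl.

Step 5
Reactants: 11 (2Z)-2-(hydroxymethyl)-3,7-dimethylocta-2,6-dienal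
Product: 12 (2Z)-2-formyl-3,7-dimethylocta-2,6-dien-1-yl methyl carbonate
Conditions: ClCO2Me, pyridine, CH2Cl2, 0 °C
Reagents that add atoms: methyl chloroformate, COC(=O)Cl
Why: Acylation of the primary alcohol installs the leaving group for the key step on the arm cis to methyl while the other arm is still an aldehyde, which fixes the differentiation of the two CH2O groups.

Step 6
Reactants: 12 (2Z)-2-formyl-3,7-dimethylocta-2,6-dien-1-yl methyl carbonate
Product: 13 (2E)-2-(hydroxymethyl)-3,7-dimethylocta-2,6-dien-1-yl methyl carbonate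
Conditions: NaBH4, CeCl3·7H2O, MeOH, −78 °C; AcOH quench
Reagents that add atoms: none
Why: Luche 1,2-reduction of the enal leaves the carbonate alone, and the cold, buffered conditions should prevent carbonate migration between the two arms, which would scramble the alkene geometry.

Step 7
Reactants: 6 [2,4,6-trihydroxy-3,5-bis(3-methylbut-2-en-1-yl)phenyl]{3-[tri(propan-2-yl)silyloxy]phenyl}methanone; 13 (2E)-2-(hydroxymethyl)-3,7-dimethylocta-2,6-dien-1-yl methyl carbonate
Product: 14 methyl (2E)-2-{[3,5-dihydroxy-2,6-bis(3-methylbut-2-en-1-yl)-4-{3-[tri(propan-2-yl)silyloxy]benzoyl}phenoxy]methyl}-3,7-dimethylocta-2,6-dien-1-yl carbonate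
Conditions: PPh3, DIAD, toluene, 0 °C → rt
Reagents that add atoms: none
Why: Mitsunobu etherification should take the most acidic, non-chelated 4-OH (para to the ketone) and, as an SN2 displacement at the primary carbon, keeps the alkene geometry with the homoprenyl chain cis to the new OCH2 group.

Step 8
Reactants: 14 methyl (2E)-2-{[3,5-dihydroxy-2,6-bis(3-methylbut-2-en-1-yl)-4-{3-[tri(propan-2-yl)silyloxy]benzoyl}phenoxy]methyl}-3,7-dimethylocta-2,6-dien-1-yl carbonate
Product: 15 racemic methyl 3-{2,4-dihydroxy-1,5-bis(3-methylbut-2-en-1-yl)-6-oxo-3-{3-[tri(propan-2-yl)silyloxy]benzoyl}cyclohexa-2,4-dien-1-yl}-3,7-dimethyl-2-methylideneoct-6-en-1-yl carbonate, (1R,3S) and (1S,3R) pair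
Conditions: o-xylene, BHT (cat.), 130 °C, sealed tube
Reagents that add atoms: none
Why: Dearomative aromatic Claisen rearrangement to the prenyl-bearing ortho carbon forms the C1–C8 bond and is held by tautomerisation to the enolised triketone; the concerted chair transition state ties the (E)-alkene geometry to the relative configuration of C1 and C8, and the product is racemic because the two faces of the arene are enantiotopic.

Step 9
Reactants: 15 racemic methyl 3-{2,4-dihydroxy-1,5-bis(3-methylbut-2-en-1-yl)-6-oxo-3-{3-[tri(propan-2-yl)silyloxy]benzoyl}cyclohexa-2,4-dien-1-yl}-3,7-dimethyl-2-methylideneoct-6-en-1-yl carbonate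
Product: 16 methyl (3S)-3-{(1R)-2,4-dihydroxy-1,5-bis(3-methylbut-2-en-1-yl)-6-oxo-3-{3-[tri(propan-2-yl)silyloxy]benzoyl}cyclohexa-2,4-dien-1-yl}-3,7-dimethyl-2-methylideneoct-6-en-1-yl carbonate
Conditions: preparative chiral SFC, amylose tris(3,5-dimethylphenylcarbamate) phase, CO2/iPrOH (0.1% HCO2H)
Reagents that add atoms: none
Why: Resolution on a chiral stationary phase separates the two enantiomers of the single diastereomer, and the enantiomer drawn is to be identified by electronic circular dichroism or by X-ray analysis of a crystalline derivative before it is carried on.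

Step 10
Reactants: 16 methyl (3S)-3-{(1R)-2,4-dihydroxy-1,5-bis(3-methylbut-2-en-1-yl)-6-oxo-3-{3-[tri(propan-2-yl)silyloxy]benzoyl}cyclohexa-2,4-dien-1-yl}-3,7-dimethyl-2-methylideneoct-6-en-1-yl carbonate
Product: 17 (1S,5S,8S)-4-hydroxy-8-methyl-7-methylidene-1,5-bis(3-methylbut-2-en-1-yl)-8-(4-methylpent-3-en-1-yl)-3-{3-[tri(propan-2-yl)silyloxy]benzoyl}bicyclo[3.3.1]non-3-ene-2,9-dione
Conditions: Pd(PPh3)4 (0.05 equiv), THF, rt → 50 °C
Reagents that add atoms: none
Why: Zerovalent palladium ionises the allylic methyl carbonate with loss of CO2, the methoxide released takes the acidic enol proton, and C5 of the resulting triketone enolate attacks a terminus of the 2-substituted π-allyl unit (intramolecular Tsuji–Trost C-allylation, the closest known reaction being the palladium-catalysed allylic annulation of dearomatised acylphloroglucinols to bicyclo[3.3.1]nonanetriones). Ring B (C1, C9, C5, C6, C7, C8) closes in a six-membered exo mode: the attacked terminus C6 and the central carbon C7 enter the ring and the other terminus stays outside as the C7 methylene; both termini are CH2 groups, so the allyl unit poses no regiochemical question. The new stereocentre C5 is controlled by the substrate, because the three-atom arm is anchored on the quaternary C1 and can reach C5 only on the face that carries the C1–C8 bond, so the C1–C8 and C5–C6 bonds must be cis on ring A. The selectivity needed is C5-alkylation over closure at the C9 or C2 oxygen and at the aroyl-bearing C3; allyl enol ethers and a C3-allylated non-enolisable triketone are allylic derivatives of strongly stabilised anions and are re-ionised by the catalyst, whereas the C5-alkylated product keeps the chelated, enolised aroyl triketone and cannot re-ionise. Since loss of CO2 makes the first ionisation irreversible, the reversible isomers should drain into 17.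

Step 11
Reactants: 17 (1S,5S,8S)-4-hydroxy-8-methyl-7-methylidene-1,5-bis(3-methylbut-2-en-1-yl)-8-(4-methylpent-3-en-1-yl)-3-{3-[tri(propan-2-yl)silyloxy]benzoyl}bicyclo[3.3.1]non-3-ene-2,9-dione
Product: 18 (1S,5S,8S)-4-methoxy-8-methyl-7-methylidene-1,5-bis(3-methylbut-2-en-1-yl)-8-(4-methylpent-3-en-1-yl)-3-{3-[tri(propan-2-yl)silyloxy]benzoyl}bicyclo[3.3.1]non-3-ene-2,9-dione
Conditions: TMSCHN2, MeOH/toluene (1:4), 0 °C
Reagents that add atoms: (trimethylsilyl)diazomethane, C[Si](C)(C)C=[N+]=[N-]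
Why: O-methylation of the vinylogous acid (C3 is blocked, so only oxygen can react) removes the acidic proton that would consume the borane, and should favour the C4 oxygen, which is remote from the C1/C8 quaternary pair.

Step 12
Reactants: 18 (1S,5S,8S)-4-methoxy-8-methyl-7-methylidene-1,5-bis(3-methylbut-2-en-1-yl)-8-(4-methylpent-3-en-1-yl)-3-{3-[tri(propan-2-yl)silyloxy]benzoyl}bicyclo[3.3.1]non-3-ene-2,9-dione; 19 1-bromo-2-methylprop-1-ene
Product: 21 (1S,5S,7S,8S)-4-methoxy-8-methyl-1,5,7-tris(3-methylbut-2-en-1-yl)-8-(4-methylpent-3-en-1-yl)-3-{3-[tri(propan-2-yl)silyloxy]benzoyl}bicyclo[3.3.1]non-3-ene-2,9-dione, via B-alkyl-9-BBN adduct 20 (not isolated)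
Conditions: 9-BBN (2 equiv), THF, 0 °C → rt; then 19, Pd(dppf)Cl2 (0.1 equiv), AsPh3, aq K3PO4, DMF, rt → 50 °C
Reagents that add atoms: none
Why: 9-BBN should add anti-Markovnikov to the only 1,1-disubstituted alkene from the exo face, the endo face being covered by ring A, so that hydrogen arrives exo and the boryl-methyl arm ends up endo (7S), and B-alkyl Suzuki–Miyaura coupling with the alkenyl bromide then completes the prenyl group without touching C7.

Step 13
Reactants: 21 (1S,5S,7S,8S)-4-methoxy-8-methyl-1,5,7-tris(3-methylbut-2-en-1-yl)-8-(4-methylpent-3-en-1-yl)-3-{3-[tri(propan-2-yl)silyloxy]benzoyl}bicyclo[3.3.1]non-3-ene-2,9-dione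
Product: 22 (1S,5S,7S,8S)-3-(3-hydroxybenzoyl)-4-methoxy-8-methyl-1,5,7-tris(3-methylbut-2-en-1-yl)-8-(4-methylpent-3-en-1-yl)bicyclo[3.3.1]non-3-ene-2,9-dione
Conditions: TBAF, AcOH (1:1), THF, 0 °C
Reagents that add atoms: none
Why: Buffered fluoride cleaves the aryl silyl ether and leaves the vinylogous methyl ester and the four trisubstituted alkenes untouched.

Step 14
Reactants: 22 (1S,5S,7S,8S)-3-(3-hydroxybenzoyl)-4-methoxy-8-methyl-1,5,7-tris(3-methylbut-2-en-1-yl)-8-(4-methylpent-3-en-1-yl)bicyclo[3.3.1]non-3-ene-2,9-dione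
Product: 23 (1S,5S,7S,8S)-4-hydroxy-3-(3-hydroxybenzoyl)-8-methyl-1,5,7-tris(3-methylbut-2-en-1-yl)-8-(4-methylpent-3-en-1-yl)bicyclo[3.3.1]non-3-ene-2,9-dione (CNP0406274.1)
Conditions: LiOH·H2O, dioxane/H2O, 90 °C; then 1 M HCl
Reagents that add atoms: lithium hydroxide monohydrate, [Li+].[OH-].O
Why: Hydroxide adds to C4 of the vinylogous ester and expels methoxide (addition–elimination), which frees the enolised triketone; no stereocentre is epimerisable, since C1, C5 and C8 are quaternary and C7 has no adjacent carbonyl.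

**Compound list**

1 | phloroglucinol | Oc1cc(O)cc(O)c1 | starting material
2 | 3-hydroxybenzoic acid | O=C(O)c1cccc(O)c1 | starting material
3 | (3-hydroxyphenyl)(2,4,6-trihydroxyphenyl)methanone | O=C(c1cccc(O)c1)c1c(O)cc(O)cc1O | intermediate
4 | prenyl bromide (1-bromo-3-methylbut-2-ene) | CC(C)=CCBr | starting material
5 | (3-hydroxyphenyl)[2,4,6-trihydroxy-3,5-bis(3-methylbut-2-en-1-yl)phenyl]methanone | CC(C)=CCc1c(O)c(CC=C(C)C)c(O)c(C(=O)c2cccc(O)c2)c1O | intermediate
6 | [2,4,6-trihydroxy-3,5-bis(3-methylbut-2-en-1-yl)phenyl]{3-[tri(propan-2-yl)silyloxy]phenyl}methanone | CC(C)=CCc1c(O)c(CC=C(C)C)c(O)c(C(=O)c2cccc(O[Si](C(C)C)(C(C)C)C(C)C)c2)c1O | intermediate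
7 | 5-bromo-2-methylpent-2-ene | CC(C)=CCCBr | starting material
8 | but-2-yn-1-ol | CC#CCO | starting material
9 | (4-methylpent-3-en-1-yl)magnesium bromide (homoprenylmagnesium bromide) | CC(C)=CCC[Mg]Br | intermediate (not isolated)
10 | bromomagnesium alkoxide of (2Z)-2-(bromomagnesio)-3,7-dimethylocta-2,6-dien-1-ol (Mg cis to the homoprenyl chain) | CC(C)=CCC/C(C)=C(/CO[Mg]Br)[Mg]Br | intermediate (not isolated)
11 | (2Z)-2-(hydroxymethyl)-3,7-dimethylocta-2,6-dienal | CC(C)=CCC/C(C)=C(/CO)C=O | intermediate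
12 | (2Z)-2-formyl-3,7-dimethylocta-2,6-dien-1-yl methyl carbonate | CC(C)=CCC/C(C)=C(/COC(=O)OC)C=O | intermediate
13 | (2E)-2-(hydroxymethyl)-3,7-dimethylocta-2,6-dien-1-yl methyl carbonate | CC(C)=CCC/C(C)=C(/COC(=O)OC)CO | intermediate
14 | methyl (2E)-2-{[3,5-dihydroxy-2,6-bis(3-methylbut-2-en-1-yl)-4-{3-[tri(propan-2-yl)silyloxy]benzoyl}phenoxy]methyl}-3,7-dimethylocta-2,6-dien-1-yl carbonate | CC(C)=CCC/C(C)=C(/COC(=O)OC)COc1c(CC=C(C)C)c(O)c(C(=O)c2cccc(O[Si](C(C)C)(C(C)C)C(C)C)c2)c(O)c1CC=C(C)C | intermediate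
15 | racemic methyl 3-{2,4-dihydroxy-1,5-bis(3-methylbut-2-en-1-yl)-6-oxo-3-{3-[tri(propan-2-yl)silyloxy]benzoyl}cyclohexa-2,4-dien-1-yl}-3,7-dimethyl-2-methylideneoct-6-en-1-yl carbonate, 1:1 mixture of the (1R,3S) and (1S,3R) enantiomers | CC(C)=CCC[C@@](C)(C(=C)COC(=O)OC)[C@@]1(CC=C(C)C)C(=O)C(CC=C(C)C)=C(O)C(C(=O)c2cccc(O[Si](C(C)C)(C(C)C)C(C)C)c2)=C1O.CC(C)=CCC[C@](C)(C(=C)COC(=O)OC)[C@]1(CC=C(C)C)C(=O)C(CC=C(C)C)=C(O)C(C(=O)c2cccc(O[Si](C(C)C)(C(C)C)C(C)C)c2)=C1O | intermediate
16 | methyl (3S)-3-{(1R)-2,4-dihydroxy-1,5-bis(3-methylbut-2-en-1-yl)-6-oxo-3-{3-[tri(propan-2-yl)silyloxy]benzoyl}cyclohexa-2,4-dien-1-yl}-3,7-dimethyl-2-methylideneoct-6-en-1-yl carbonate (C1 and C8 as in the target) | CC(C)=CCC[C@@](C)(C(=C)COC(=O)OC)[C@@]1(CC=C(C)C)C(=O)C(CC=C(C)C)=C(O)C(C(=O)c2cccc(O[Si](C(C)C)(C(C)C)C(C)C)c2)=C1O | intermediate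
17 | (1S,5S,8S)-4-hydroxy-8-methyl-7-methylidene-1,5-bis(3-methylbut-2-en-1-yl)-8-(4-methylpent-3-en-1-yl)-3-{3-[tri(propan-2-yl)silyloxy]benzoyl}bicyclo[3.3.1]non-3-ene-2,9-dione | CC(C)=CCC[C@@]1(C)C(=C)C[C@]2(CC=C(C)C)C(=O)[C@@]1(CC=C(C)C)C(=O)C(C(=O)c1cccc(O[Si](C(C)C)(C(C)C)C(C)C)c1)=C2O | intermediate
18 | (1S,5S,8S)-4-methoxy-8-methyl-7-methylidene-1,5-bis(3-methylbut-2-en-1-yl)-8-(4-methylpent-3-en-1-yl)-3-{3-[tri(propan-2-yl)silyloxy]benzoyl}bicyclo[3.3.1]non-3-ene-2,9-dione | CC(C)=CCC[C@@]1(C)C(=C)C[C@]2(CC=C(C)C)C(=O)[C@@]1(CC=C(C)C)C(=O)C(C(=O)c1cccc(O[Si](C(C)C)(C(C)C)C(C)C)c1)=C2OC | intermediate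
19 | 1-bromo-2-methylprop-1-ene | CC(C)=CBr | starting material
20 | (1S,5S,7S,8S)-7-[(9-borabicyclo[3.3.1]nonan-9-yl)methyl]-4-methoxy-8-methyl-1,5-bis(3-methylbut-2-en-1-yl)-8-(4-methylpent-3-en-1-yl)-3-{3-[tri(propan-2-yl)silyloxy]benzoyl}bicyclo[3.3.1]non-3-ene-2,9-dione | CC(C)=CCC[C@@]1(C)[C@@H](CB3C4CCCC3CCC4)C[C@]2(CC=C(C)C)C(=O)[C@@]1(CC=C(C)C)C(=O)C(C(=O)c1cccc(O[Si](C(C)C)(C(C)C)C(C)C)c1)=C2OC | intermediate (not isolated)
21 | (1S,5S,7S,8S)-4-methoxy-8-methyl-1,5,7-tris(3-methylbut-2-en-1-yl)-8-(4-methylpent-3-en-1-yl)-3-{3-[tri(propan-2-yl)silyloxy]benzoyl}bicyclo[3.3.1]non-3-ene-2,9-dione | CC(C)=CCC[C@@]1(C)[C@@H](CC=C(C)C)C[C@]2(CC=C(C)C)C(=O)[C@@]1(CC=C(C)C)C(=O)C(C(=O)c1cccc(O[Si](C(C)C)(C(C)C)C(C)C)c1)=C2OC | intermediate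
22 | (1S,5S,7S,8S)-3-(3-hydroxybenzoyl)-4-methoxy-8-methyl-1,5,7-tris(3-methylbut-2-en-1-yl)-8-(4-methylpent-3-en-1-yl)bicyclo[3.3.1]non-3-ene-2,9-dione | CC(C)=CCC[C@@]1(C)[C@@H](CC=C(C)C)C[C@]2(CC=C(C)C)C(=O)[C@@]1(CC=C(C)C)C(=O)C(C(=O)c1cccc(O)c1)=C2OC | intermediate
23 | (1S,5S,7S,8S)-4-hydroxy-3-(3-hydroxybenzoyl)-8-methyl-1,5,7-tris(3-methylbut-2-en-1-yl)-8-(4-methylpent-3-en-1-yl)bicyclo[3.3.1]non-3-ene-2,9-dione (CNP0406274.1) | CC(C)=CCC[C@@]1(C)[C@@H](CC=C(C)C)C[C@]2(CC=C(C)C)C(=O)[C@@]1(CC=C(C)C)C(=O)C(C(=O)c1cccc(O)c1)=C2O | target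

**Step count and risks**

Total step count: 14. Longest linear sequence: 11 steps (steps 1–3 and 7–14, or equally steps 4–6 and 7–14).

Steps most likely to fail:

1. Step 10 (key step). The ring could close through the C9 or C2 oxygen, or at the aroyl-bearing C3, without reverting, or the π-allyl complex could decay before C5 captures it. Fallback, from 16 back to 17, changes the bond-forming event from a polar to a radical one. With Pd(PPh3)4 and PhSO2Na in THF/MeOH the π-allyl complex is trapped intermolecularly by sulfinate to give the allyl phenyl sulfone F1. Oxidation of its enolised triketone with Mn(OAc)3·2H2O in AcOH at rt should then give the C5-centred radical, which adds to the methylene terminus (six-membered closure) and expels the benzenesulfonyl radical from the tertiary C7 radical. This forms the same C5–C6 bond and the same C7 methylene, so the route is rejoined at 17.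

2. Step 8. The rearrangement could run through the boat instead of the chair transition state, which gives the wrong relative configuration at C1/C8. Fallback, from 6 and 11 back to 15, uses the geometric isomer of the ether, for which the boat gives the right diastereomer. Mitsunobu coupling of 6 with the hydroxy-enal 11 (PPh3, DIAD) gives the aryl ether aldehyde F2. Luche reduction (NaBH4, CeCl3·7H2O) gives the allylic alcohol F3. ClCO2Me/pyridine at −20 °C should acylate the primary alcohol before the chelated, doubly flanked phenols and give the (Z)-ether carbonate F4, the geometric isomer of 14. Its thermal rearrangement then returns to 15.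

3. Step 12. A carbonyl group could be reduced by the dialkylborane, the hindered methylene could hydroborate sluggishly, or the β-branched alkylborane could transmetalate slowly. Fallback, from 18 back to 21, uses catalytic hydroboration and an isolable boronate. [Ir(cod)Cl]2/dppe with pinacolborane (which does not reduce ketones without a catalyst) should give the primary pinacol boronate F5, with the same exo-face delivery of hydrogen. Suzuki–Miyaura coupling of F5 with 19 (Pd(OAc)2, RuPhos, K3PO4, toluene/H2O, 80 °C) returns to 21.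

**Further compounds**

F1 | step 10 | (4R)-4-[(3R)-2-(benzenesulfonylmethyl)-3,7-dimethylocta-1,6-dien-3-yl]-3,5-dihydroxy-4,6-bis(3-methylbut-2-en-1-yl)-2-{3-[tri(propan-2-yl)silyloxy]benzoyl}cyclohexa-2,5-dien-1-one tautomer (allyl phenyl sulfone analogue of 16) | CC(C)=CCC[C@@](C)(C(=C)CS(=O)(=O)c3ccccc3)[C@@]1(CC=C(C)C)C(=O)C(CC=C(C)C)=C(O)C(C(=O)c2cccc(O[Si](C(C)C)(C(C)C)C(C)C)c2)=C1O
F2 | step 8 | (2Z)-2-{[3,5-dihydroxy-2,6-bis(3-methylbut-2-en-1-yl)-4-{3-[tri(propan-2-yl)silyloxy]benzoyl}phenoxy]methyl}-3,7-dimethylocta-2,6-dienal | CC(C)=CCC/C(C)=C(/COc1c(CC=C(C)C)c(O)c(C(=O)c2cccc(O[Si](C(C)C)(C(C)C)C(C)C)c2)c(O)c1CC=C(C)C)C=O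
F3 | step 8 | (2E)-2-{[3,5-dihydroxy-2,6-bis(3-methylbut-2-en-1-yl)-4-{3-[tri(propan-2-yl)silyloxy]benzoyl}phenoxy]methyl}-3,7-dimethylocta-2,6-dien-1-ol | CC(C)=CCC/C(C)=C(/COc1c(CC=C(C)C)c(O)c(C(=O)c2cccc(O[Si](C(C)C)(C(C)C)C(C)C)c2)c(O)c1CC=C(C)C)CO
F4 | step 8 | methyl (2Z)-2-{[3,5-dihydroxy-2,6-bis(3-methylbut-2-en-1-yl)-4-{3-[tri(propan-2-yl)silyloxy]benzoyl}phenoxy]methyl}-3,7-dimethylocta-2,6-dien-1-yl carbonate | CC(C)=CCC/C(C)=C(/COc1c(CC=C(C)C)c(O)c(C(=O)c2cccc(O[Si](C(C)C)(C(C)C)C(C)C)c2)c(O)c1CC=C(C)C)COC(=O)OC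
F5 | step 12 | (1S,5S,7S,8S)-4-methoxy-8-methyl-1,5-bis(3-methylbut-2-en-1-yl)-8-(4-methylpent-3-en-1-yl)-7-[(4,4,5,5-tetramethyl-1,3,2-dioxaborolan-2-yl)methyl]-3-{3-[tri(propan-2-yl)silyloxy]benzoyl}bicyclo[3.3.1]non-3-ene-2,9-dione | CC(C)=CCC[C@@]1(C)[C@@H](CB3OC(C)(C)C(C)(C)O3)C[C@]2(CC=C(C)C)C(=O)[C@@]1(CC=C(C)C)C(=O)C(C(=O)c1cccc(O[Si](C(C)C)(C(C)C)C(C)C)c1)=C2OC
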